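## The problem

The target, numbered 19 below, is a C40 carotenoid of the 2,6-cyclolycopene-1,5-diol type. In carotenoid numbering, an all-E chain of ten conjugated double bonds (C7=C8 to C5'=C6') ends on one side in an open tail with an isolated 1',2'-alkene and is bonded on the other side through C7 to a single cyclopentane made of C2, C3, C4, C5 and C6. The ring holds three contiguous stereocentres: C5 (tertiary methyl carbinol, R), C6 (the CH that carries the chain, S) and C2 (the CH that carries the 2-hydroxypropan-2-yl group C1, R). The C5 hydroxyl is cis to the C6–C7 bond and the C2 branch is trans to it. Only C2 has a counterpart that can be bought enantiopure (C4 of limonene), so C2 has to direct C6, and the 1,2-relationship C5/C6 is best locked by a ring fusion. The decaene does not tolerate acid, oxidants, light or long heating in air, so it has to be built separately and joined to the ring last. Both tertiary alcohols dehydrate under acid, and because the C5 hydroxyl is β to C7, every C7 carbonyl intermediate is an aldol that can open by retro-aldol reaction, eliminate or epimerise at C6 under base. The C1 hydroxyl is γ to C7 and would lactonise onto a C7 acid in an open-chain precursor, so it has to stay masked until the ring exists. The enabling feature is the array O–C5–C6–C7: its oxygen and C7 are cis on the cyclopentane, which is the connectivity of a 2-oxetanone fused across C5–C6 (a 6-oxabicyclo[3.2.0]heptan-7-one). Opening that bicycle at C5–C6 and O–C7 leaves a 6-oxo acid whose only stereocentre is C2.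

## Retrosynthesis

**Cut at C7=C8.** Target 19 is divided into the C10 ring aldehyde 10 and the C30 phosphonium salt 17, which reacts as ylide 18. The neighbouring cuts (C9=C10, C11=C12, C15=C15') would all require chain extension on the sensitive β-hydroxy aldehyde. This cut alone leaves every stereocentre in a small, polyene-free piece, and 17 carries no stereocentre. The forward olefination meets a hindered, α-branched aldehyde, has to run without strong base, and must end with an E double bond. Thermal equilibration should provide the E geometry, because a Z bond next to the C9 methyl group is strained.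

**Cut at C7'=C8'.** Salt 17 is traced through alcohol 16 to aldehyde 15. Aldehyde 15 is divided into the symmetric C20 dialdehyde 13 and the geranyl ylide 14, which comes from salt 12 and bromide 11. Compared with a cut at C11'=C12', this uses two commercial blocks directly and builds the whole C30 chain in one carbon–carbon bond formation. The forward reaction must stop after one aldehyde group of 13 has reacted. An excess of 13 and the lower electrophilicity of 15 serve that purpose.

**Functional-group changes at C7 and C1.** Aldehyde 10 is taken back to triol 9 (oxidation level of C7), 9 to the isopropenyl diol 8 (C1–O bond, Markovnikov hydration) and 8 to β-lactone 7 (reduction at C7). The C1 carbinol stays an alkene until the ring exists, because a free C1 hydroxyl in acid 4 would close a γ-lactone onto C7 and leave no acyl group to activate. It is introduced only after the lactone has been reduced, so that the strained ring never faces a neighbouring hydroxyl. Each step changes one group and touches no stereocentre.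

**Cut at C5–C6 and O–C7.** β-Lactone 7 is opened at both bonds to the open-chain keto acid 4. In the forward sense 4 is activated as acylammonium salt 5 and passes through aldolate 6. The neighbouring cut, C5–C6 alone at the aldehyde level (an aldol of 3), forms the same carbon–carbon bond but leaves the cis relationship of O and C7 to equilibrium, whereas the lactone enforces it. Cuts at C2–C6 or C4–C5 do not lead back to a purchasable chiral compound. Two rings and two stereocentres are removed and one stereocentre remains. The forward reaction has to select the enolate face anti to the isopropenyl group.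

**Cut of the terpene ring.** Acid 4 comes from keto aldehyde 3 by oxidation, and 3 from the commercial terpene oxide 1 by cleavage of its C1–C2 bond through diol 2. Overall the six-membered ring of 1 is contracted: its methyl-bearing carbon becomes C5, its oxirane CH becomes the exocyclic C7, and its C4 becomes C2 of the target without ever being touched. Periodate cleavage and a chlorite oxidation are all that is asked, and the 1,1-disubstituted alkene must survive both.

## Roads not taken

**Alternative 1: ring contraction of a cyclohexenone.** The bond made is C2–C3. The diazo enone A1, reached from a para-substituted phenol by oxidative dearomatisation, silylation, enantioselective conjugate vinylation and diazo transfer, would lose N2 on irradiation in methanol. C3 shifts from the carbonyl carbon C1 to the carbene carbon C2, and the ketene is trapped as methyl ester A2.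
- Merits: the C5 carbinol and its cis relationship to the C6 vinyl group are fixed early, the vinyl group is a ready handle for C7, and either enantiomer follows from the choice of catalyst. In this respect it is better than the chosen plan, which is tied to the chiral pool.
- Weak points for this target: C2 emerges undefined from ketene protonation and must be corrected by epimerisation. The ring alkene of A2 has to be saturated next to a vinyl group. The ester still needs two methyl additions, the silyl group has to come off, and enantiocontrol rests on a desymmetrisation that must be developed.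
- Comparison: roughly ten operations would be needed to reach the oxidation pattern of 10, against six. The chosen plan offsets its dependence on the chiral pool with a two-step precursor and with all three centres set under substrate and ring-fusion control.

**Alternative 2: reductive closure at C4–C5.** The iodo β-keto ester A3 would be treated with SmI2. The C4 radical or organosamarium adds to the chelated C5 ketone and gives hydroxy ester A4 with hydroxyl and ester cis.
- Merits: chelation delivers the same cis O–C5–C6–C7 array as the lactone. A4 is an unstrained, storable ester and would join the route at diol 8 after hydride reduction. In stereochemical outcome at C5/C6 and in robustness of the product it is as good as, or better than, β-lactone 7.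
- Weak points: A3 has no short origin. Its C2 centre needs its own asymmetric construction, its C6 centre is a labile β-keto ester position so the C2/C6 relationship is decided only during closure, and the reagent is stoichiometric.
- Comparison: the chosen plan offsets the strained and less storable 7 with a precursor two steps from a commercial terpene oxide and with catalytic activation without metal reductants.

**Alternative 3: cation–olefin closure at C2–C6.** The cis vinyl epoxide A5 is available in three operations from the Z-configured C10 allylic terpene alcohol (asymmetric epoxidation, oxidation, methylenation). Acid would open it at the allylic carbon C6 while the C1=C2 alkene attacks C6 with inversion, and water would capture the C1 cation to give diol A6.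
- Merits: it is the shortest road. Ring, C5 carbinol and C1 carbinol arise in one step, and ozonolysis of the vinyl group of A6 would give aldehyde 10 after about five operations in all, against six. In step economy and in avoiding a separate hydration it is better.
- Weak points: three selectivities are uncontrolled. Opening at tertiary C5 competes with opening at C6. Inversion at C6 holds only while the opening stays concerted and is lost through an allyl cation. The configuration at C2 depends on the folding of a flexible chain with no strong bias, so epimers at C2 and C6 are to be expected.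
- Comparison: the chosen plan offsets one extra step with three stereocentres fixed by mechanism instead of by separation.

Key step: step 3

Remark: commercial (4R)-limonene 1,2-oxide is a cis/trans mixture at the oxirane; both isomers converge on 3, so it is used as bought.

## Route

Step 1
Reactants: 1 (4R)-limonene 1,2-oxide [(4R)-1-methyl-4-(prop-1-en-2-yl)-7-oxabicyclo[4.1.0]heptane, cis/trans mixture at the oxirane]
Product: 3 (3R)-6-oxo-3-(prop-1-en-2-yl)heptanal, via trans-diol 2 (not isolated)
Conditions: H5IO6 (1.2 equiv), THF/H2O, 0 °C to rt
Reagents that add atoms: water, O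
Why: Acid-catalysed hydrolysis of both oxirane isomers should converge on the trans-diaxial diol 2, which periodate cleaves (Malaprade glycol cleavage) to the keto aldehyde. The stereocentre is not α to either carbonyl group and the 1,1-disubstituted alkene is inert to periodic acid.

Step 2
Reactants: 3 (3R)-6-oxo-3-(prop-1-en-2-yl)heptanal
Product: 4 (3R)-6-oxo-3-(prop-1-en-2-yl)heptanoic acid
Conditions: NaClO2, NaH2PO4, 2-methylbut-2-ene (excess), t-BuOH/H2O, 0 °C to rt
Reagents that add atoms: sodium chlorite, [Na+].[O-]Cl=O
Why: Pinnick oxidation converts only the aldehyde. The hypochlorous acid formed is taken up by the excess trisubstituted alkene, so the isopropenyl group, the methyl ketone and the stereocentre should be left alone.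

Step 3
Reactants: 4 (3R)-6-oxo-3-(prop-1-en-2-yl)heptanoic acid
Product: 7 (1S,2R,5R)-5-methyl-2-(prop-1-en-2-yl)-6-oxabicyclo[3.2.0]heptan-7-one, via acylammonium tosylate 5 (not isolated), via ammonium aldolate 6 (not isolated)
Conditions: TsCl (1.25 equiv), 4-pyrrolidinopyridine (1.5 equiv), iPr2NEt (4 equiv), CH2Cl2 (0.05 M), 23 °C, 4 added slowly
Reagents that add atoms: none
Why: This is an intramolecular nucleophile-catalysed aldol-lactonisation of a 6-oxo acid to a bicyclic β-lactone, a reaction type established for keto acids with a methyl ketone acceptor and a single enolisable acyl position. TsCl activates the carboxyl group of 4 and 4-pyrrolidinopyridine takes over the acyl group to give acylammonium salt 5, whose C6 methylene is deprotonated by iPr2NEt to the ammonium enolate. The enolate carbon C6 adds to the C5 ketone in a 5-(enolexo)-exo-trig aldol that closes the cyclopentane and gives aldolate 6; the tertiary alkoxide then attacks C7 in a 4-exo-trig acyl substitution that closes the oxetanone and releases the pyridine. C5 is controlled by the ring fusion: only the aldolate with O and C7 cis can lactonise to the bicyclo[3.2.0] system, and a trans aldolate can only revert. C6 is controlled by C2: with the C2–H bond eclipsing the enolate plane to avoid allylic 1,3-strain, the tether reaches the ketone from one face and the isopropenyl group lies pseudo-equatorial on the other, which places C7 trans to it. The selectivities needed are this face selection and ring closure in preference to acyl transfer between molecules; the first rests on the C2 substituent next to the enolate carbon, the second on slow addition at high dilution. C2 is β to the acyl group and cannot enolise, so the terpene-derived configuration is not at risk.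

Step 4
Reactants: 7 (1S,2R,5R)-5-methyl-2-(prop-1-en-2-yl)-6-oxabicyclo[3.2.0]heptan-7-one
Product: 8 (1R,2R,3R)-2-(hydroxymethyl)-1-methyl-3-(prop-1-en-2-yl)cyclopentan-1-ol
Conditions: LiAlH4, THF, 0 °C; then H2O, aq. NaOH (Fieser work-up)
Reagents that add atoms: none
Why: Hydride reduction of the strained lactone proceeds by acyl–oxygen cleavage, so the C5–O bond and its configuration are kept. The aldehyde stage is reduced at once as its alkoxide and C6 should not epimerise; the isolated alkene is inert.

Step 5
Reactants: 8 (1R,2R,3R)-2-(hydroxymethyl)-1-methyl-3-(prop-1-en-2-yl)cyclopentan-1-ol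
Product: 9 (1R,2R,3R)-2-(hydroxymethyl)-3-(2-hydroxypropan-2-yl)-1-methylcyclopentan-1-ol
Conditions: Co(acac)2 (20 mol%), PhSiH3 (2.5 equiv), O2 (1 atm), THF, rt
Reagents that add atoms: dioxygen, O=O
Why: Mukaiyama hydration: hydrogen-atom transfer from the hydride formed from Co(acac)2 and PhSiH3 gives the tertiary C1 radical, which is captured by O2 and reduced to the alcohol with Markovnikov regiochemistry. C1 is not a stereocentre, free hydroxyls are tolerated and no ring centre is involved.

Step 6
Reactants: 9 (1R,2R,3R)-2-(hydroxymethyl)-3-(2-hydroxypropan-2-yl)-1-methylcyclopentan-1-ol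
Product: 10 (1S,2R,5R)-2-hydroxy-5-(2-hydroxypropan-2-yl)-2-methylcyclopentane-1-carbaldehyde
Conditions: TEMPO (10 mol%), PhI(OAc)2 (1.1 equiv), CH2Cl2, rt; used without storage
Reagents that add atoms: none
Why: Oxoammonium (TEMPO) oxidation acts only on the primary alcohol, and the medium is free of base, so retro-aldol opening and epimerisation at C6 should not set in. Over-oxidation through a lactol is not expected because the C1 hydroxyl is trans to C7 and the C5 hydroxyl could only form a four-membered lactol.

Step 7
Reactants: 11 geranyl bromide [(2E)-1-bromo-3,7-dimethylocta-2,6-diene]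
Product: 12 [(2E)-3,7-dimethylocta-2,6-dien-1-yl]triphenylphosphonium bromide
Conditions: PPh3 (1.05 equiv), toluene, rt, dark
Reagents that add atoms: triphenylphosphine, c1ccc(cc1)P(c1ccccc1)c1ccccc1
Why: SN2 quaternisation of a primary allylic bromide; the E trisubstituted alkene is not involved and the salt should crystallise from toluene.

Step 8
Reactants: 12 [(2E)-3,7-dimethylocta-2,6-dien-1-yl]triphenylphosphonium bromide; 13 crocetin dialdehyde [(2E,4E,6E,8E,10E,12E,14E)-2,6,11,15-tetramethylhexadeca-2,4,6,8,10,12,14-heptaenedial]
Product: 15 apo-8'-lycopenal [(2E,4E,6E,8E,10E,12E,14E,16E,18E)-2,6,11,15,19,23-hexamethyltetracosa-2,4,6,8,10,12,14,16,18,22-decaenal], via geranylidene ylide 14 (not isolated)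
Conditions: NaOMe (1.0 equiv, added slowly), 13 (3 equiv, excess recovered), CH2Cl2/MeOH, 0 °C to rt, dark; then heptane, reflux
Reagents that add atoms: none
Why: Wittig reaction of an allylic ylide with a polyene dialdehyde, the classical C10 + C20 way into the lycopene chain. One-fold reaction is favoured by the excess of 13 and by the lower electrophilicity of the longer polyenal 15. Z geometry at the new C7'=C8' bond is strained against the C9' methyl group and should equilibrate to E on heating.

Step 9
Reactants: 15 apo-8'-lycopenal
Product: 16 apo-8'-lycopenol [(2E,4E,6E,8E,10E,12E,14E,16E,18E)-2,6,11,15,19,23-hexamethyltetracosa-2,4,6,8,10,12,14,16,18,22-decaen-1-ol]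
Conditions: NaBH4, THF/EtOH, 0 °C, dark, Ar
Reagents that add atoms: none
Why: 1,2-Reduction of a polyenal by borohydride, routine in carotenoid chemistry; the polyene is not reduced.

Step 10
Reactants: 16 apo-8'-lycopenol
Product: 17 [(2E,4E,6E,8E,10E,12E,14E,16E,18E)-2,6,11,15,19,23-hexamethyltetracosa-2,4,6,8,10,12,14,16,18,22-decaen-1-yl]triphenylphosphonium bromide
Conditions: PPh3·HBr (1.1 equiv), CH2Cl2/MeOH, 0 °C to rt, dark, Ar
Reagents that add atoms: triphenylphosphine hydrobromide, Br.c1ccc(cc1)P(c1ccccc1)c1ccccc1
Why: The standard preparation of carotenoid Wittig salts: the polyenylic alcohol ionises to a delocalised cation, which the phosphine captures at the chain terminus so that full conjugation is kept.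

Step 11
Reactants: 17 C30 phosphonium bromide; 10 (1S,2R,5R)-2-hydroxy-5-(2-hydroxypropan-2-yl)-2-methylcyclopentane-1-carbaldehyde
Product: 19 (2R,5R,6S)-2,6-cyclolycopene-1,5-diol [(1R,2S,3R)-3-(2-hydroxypropan-2-yl)-1-methyl-2-[(1E,3E,5E,7E,9E,11E,13E,15E,17E,19E)-3,7,12,16,20,24-hexamethylpentacosa-1,3,5,7,9,11,13,15,17,19,23-undecaen-1-yl]cyclopentan-1-ol], via polyenylidene ylide 18 (not isolated)
Conditions: 17 (1.2 equiv), 1,2-epoxybutane/EtOH, reflux, dark, Ar; then heptane, 90 °C, crystallisation
Reagents that add atoms: none
Why: Wittig reaction under the epoxide conditions used for base-sensitive carotenoid partners: bromide opens the epoxide, and the resulting alkoxide generates ylide 18 in low concentration, so the free β-hydroxy aldehyde never meets a strong base. The weakly basic, delocalised ylide should not deprotonate the tertiary hydroxyls or the hindered C6–H, so the three stereocentres are carried through unchanged. Z geometry at the new C7=C8 bond is strained against the C9 methyl group and should equilibrate to E on heating.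

## Compound list

1 | (4R)-limonene 1,2-oxide, (4R)-1-methyl-4-(prop-1-en-2-yl)-7-oxabicyclo[4.1.0]heptane, cis/trans mixture at the oxirane | CC12OC2C[C@@H](CC1)C(C)=C | starting material
2 | (1S,2S,4R)-1-methyl-4-(prop-1-en-2-yl)cyclohexane-1,2-diol | C[C@]1(O)CC[C@H](C[C@@H]1O)C(C)=C | intermediate (not isolated)
3 | (3R)-6-oxo-3-(prop-1-en-2-yl)heptanal | O=CC[C@H](C(C)=C)CCC(C)=O | intermediate
4 | (3R)-6-oxo-3-(prop-1-en-2-yl)heptanoic acid | OC(=O)C[C@H](C(C)=C)CCC(C)=O | intermediate
5 | 1-[(3R)-6-oxo-3-(prop-1-en-2-yl)heptanoyl]-4-(pyrrolidin-1-yl)pyridin-1-ium 4-methylbenzenesulfonate | O=C(C[C@H](C(C)=C)CCC(C)=O)[n+]1ccc(cc1)N1CCCC1.Cc1ccc(cc1)S(=O)(=O)[O-] | intermediate (not isolated)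
6 | 1-{[(1S,2R,5R)-2-methyl-2-oxido-5-(prop-1-en-2-yl)cyclopentyl]carbonyl}-4-(pyrrolidin-1-yl)pyridin-1-ium (zwitterion) | O=C([C@H]1[C@H](C(C)=C)CC[C@@]1(C)[O-])[n+]1ccc(cc1)N1CCCC1 | intermediate (not isolated)
7 | (1S,2R,5R)-5-methyl-2-(prop-1-en-2-yl)-6-oxabicyclo[3.2.0]heptan-7-one (cis-fused β-lactone, isopropenyl trans to the lactone carbonyl) | O=C2[C@H]1[C@H](C(C)=C)CC[C@@]1(C)O2 | intermediate
8 | (1R,2R,3R)-2-(hydroxymethyl)-1-methyl-3-(prop-1-en-2-yl)cyclopentan-1-ol | OC[C@H]1[C@H](C(C)=C)CC[C@@]1(C)O | intermediate
9 | (1R,2R,3R)-2-(hydroxymethyl)-3-(2-hydroxypropan-2-yl)-1-methylcyclopentan-1-ol | OC[C@H]1[C@H](C(C)(C)O)CC[C@@]1(C)O | intermediate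
10 | (1S,2R,5R)-2-hydroxy-5-(2-hydroxypropan-2-yl)-2-methylcyclopentane-1-carbaldehyde | O=C[C@H]1[C@H](C(C)(C)O)CC[C@@]1(C)O | intermediate
11 | geranyl bromide, (2E)-1-bromo-3,7-dimethylocta-2,6-diene | CC(C)=CCC/C(C)=C/CBr | starting material
12 | [(2E)-3,7-dimethylocta-2,6-dien-1-yl]triphenylphosphonium bromide | CC(C)=CCC/C(C)=C/C[P+](c1ccccc1)(c1ccccc1)c1ccccc1.[Br-] | intermediate
13 | crocetin dialdehyde, (2E,4E,6E,8E,10E,12E,14E)-2,6,11,15-tetramethylhexadeca-2,4,6,8,10,12,14-heptaenedial | O=C/C(C)=C/C=C/C(C)=C/C=C/C=C(C)/C=C/C=C(C)/C=O | starting material
14 | [(2E)-3,7-dimethylocta-2,6-dien-1-ylidene]triphenyl-λ5-phosphane | CC(C)=CCC/C(C)=C/C=P(c1ccccc1)(c1ccccc1)c1ccccc1 | intermediate (not isolated)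
15 | apo-8'-lycopenal, (2E,4E,6E,8E,10E,12E,14E,16E,18E)-2,6,11,15,19,23-hexamethyltetracosa-2,4,6,8,10,12,14,16,18,22-decaenal | CC(C)=CCC/C(C)=C/C=C/C(C)=C/C=C/C(C)=C/C=C/C=C(C)/C=C/C=C(C)/C=O | intermediate
16 | apo-8'-lycopenol, (2E,4E,6E,8E,10E,12E,14E,16E,18E)-2,6,11,15,19,23-hexamethyltetracosa-2,4,6,8,10,12,14,16,18,22-decaen-1-ol | CC(C)=CCC/C(C)=C/C=C/C(C)=C/C=C/C(C)=C/C=C/C=C(C)/C=C/C=C(C)/CO | intermediate
17 | [(2E,4E,6E,8E,10E,12E,14E,16E,18E)-2,6,11,15,19,23-hexamethyltetracosa-2,4,6,8,10,12,14,16,18,22-decaen-1-yl]triphenylphosphonium bromide | CC(C)=CCC/C(C)=C/C=C/C(C)=C/C=C/C(C)=C/C=C/C=C(C)/C=C/C=C(C)/C[P+](c1ccccc1)(c1ccccc1)c1ccccc1.[Br-] | intermediate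
18 | [(2E,4E,6E,8E,10E,12E,14E,16E,18E)-2,6,11,15,19,23-hexamethyltetracosa-2,4,6,8,10,12,14,16,18,22-decaen-1-ylidene]triphenyl-λ5-phosphane | CC(C)=CCC/C(C)=C/C=C/C(C)=C/C=C/C(C)=C/C=C/C=C(C)/C=C/C=C(C)/C=P(c1ccccc1)(c1ccccc1)c1ccccc1 | intermediate (not isolated)
19 | (2R,5R,6S)-2,6-cyclolycopene-1,5-diol, (1R,2S,3R)-3-(2-hydroxypropan-2-yl)-1-methyl-2-[(1E,3E,5E,7E,9E,11E,13E,15E,17E,19E)-3,7,12,16,20,24-hexamethylpentacosa-1,3,5,7,9,11,13,15,17,19,23-undecaen-1-yl]cyclopentan-1-ol | CC(C)=CCC/C(C)=C/C=C/C(C)=C/C=C/C(C)=C/C=C/C=C(C)/C=C/C=C(C)/C=C/[C@H]1[C@H](C(C)(C)O)CC[C@@]1(C)O | target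

## Step count and risks

Total step count: 11. Longest linear sequence: 7 steps (steps 1 to 6, then step 11); the polyene branch is 5 steps (steps 7 to 11).

Least certain steps:

**Step 3 (key step).** The most likely failure is incomplete face selection by C2 at the enolate carbon, or acyl transfer between molecules outrunning the aldol when the concentration of activated acid is too high. Fallback: leave the lactone aside and form the same C5–C6 bond by an enamine aldol. It sets out from keto aldehyde 3. Catalytic pyrrolidine/AcOH forms the aldehyde enamine, which adds to the methyl ketone (5-enolexo closure) to give (1S,2R,5R)-2-hydroxy-2-methyl-5-(prop-1-en-2-yl)cyclopentane-1-carbaldehyde F1. Because this aldol is reversible and C6 is epimerisable, equilibration should favour the isomer with the formyl group trans to the isopropenyl group and hydrogen-bonded to the cis hydroxyl. NaBH4 reduction of F1 gives diol 8, where the route is rejoined. The cost is that the cis relationship then rests on equilibrium and not on a ring fusion.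

**Step 11.** The most likely failure is slow addition of the delocalised ylide to the hindered aldehyde. That leaves time for retro-aldol opening, for epimerisation at C6 followed by lactol formation with the C1 hydroxyl, or for β-elimination of the free hydroxy aldehyde. Fallback: mask both tertiary hydroxyls so that a preformed ylide and a strong base can be used. It sets out from triol 9. TMSCl/imidazole in DMF gives the tris(trimethylsilyl) ether F2. Swern oxidation (oxalyl chloride, DMSO, then Et3N), which cleaves and oxidises a primary trimethylsilyl ether beside hindered ones, gives the bis(trimethylsilyl) aldehyde F3. Wittig reaction of F3 with ylide 18, preformed from 17 with NaN(SiMe3)2 in THF at −78 °C, followed by thermal equilibration, gives the bis(trimethylsilyl) ether F4 of the target. Bu4NF in THF removes the silyl groups and returns to the route at 19.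

**Step 10.** The most likely failure is acid-induced isomerisation or decomposition of the polyene and of the trisubstituted alkenes of the tail while the allylic cation is being trapped, or capture of that cation by solvent. Fallback: reverse the polarity of the C7=C8 olefination so that aldehyde 15 is used directly and steps 9 and 10 fall away. It sets out from triol 9. Mitsunobu reaction at the primary hydroxyl with 1-phenyl-1H-tetrazole-5-thiol (PPh3, DIAD, THF) gives the sulfide F5. Oxidation with H2O2 and catalytic (NH4)6Mo7O24 in EtOH gives the sulfone F6. Julia–Kocienski olefination of F6 with aldehyde 15 (LiN(SiMe3)2, THF, −78 °C, the tertiary hydroxyls being far less acidic than the sulfonyl CH2), followed by thermal equilibration, returns to the route at 19.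

**Step 5.** The most likely failure is reduction of the C1 radical to the saturated isopropyl group, or incomplete reduction at the peroxide stage. Fallback: ionic chemistry, carried out one step earlier. It sets out from β-lactone 7. mCPBA (CH2Cl2, NaHCO3, 0 °C) epoxidises the 1,1-disubstituted alkene to the epoxy lactone F7, as both epimers at the new oxirane carbon, which is of no consequence. LiAlH4 in THF then opens the oxirane at its CH2 terminus and reduces the lactone in the same operation. This gives triol 9 directly, where the route is rejoined, and step 4 is not needed.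

## Further compounds

F1 | step 3 | (1S,2R,5R)-2-hydroxy-2-methyl-5-(prop-1-en-2-yl)cyclopentane-1-carbaldehyde | O=C[C@H]1[C@H](C(C)=C)CC[C@@]1(C)O
F2 | step 11 | (1R,2R,3R)-1-methyl-1-(trimethylsilyloxy)-2-[(trimethylsilyloxy)methyl]-3-[2-(trimethylsilyloxy)propan-2-yl]cyclopentane | C[Si](C)(C)OC[C@H]1[C@H](C(C)(C)O[Si](C)(C)C)CC[C@@]1(C)O[Si](C)(C)C
F3 | step 11 | (1S,2R,5R)-2-methyl-2-(trimethylsilyloxy)-5-[2-(trimethylsilyloxy)propan-2-yl]cyclopentane-1-carbaldehyde | O=C[C@H]1[C@H](C(C)(C)O[Si](C)(C)C)CC[C@@]1(C)O[Si](C)(C)C
F4 | step 11 | (2R,5R,6S)-1,5-bis(trimethylsilyloxy)-2,6-cyclolycopene, the bis(trimethylsilyl) ether of 19 | CC(C)=CCC/C(C)=C/C=C/C(C)=C/C=C/C(C)=C/C=C/C=C(C)/C=C/C=C(C)/C=C/[C@H]1[C@H](C(C)(C)O[Si](C)(C)C)CC[C@@]1(C)O[Si](C)(C)C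
F5 | step 10 | (1R,2S,3R)-3-(2-hydroxypropan-2-yl)-1-methyl-2-{[(1-phenyl-1H-tetrazol-5-yl)sulfanyl]methyl}cyclopentan-1-ol | c1ccc(cc1)-n1nnnc1SC[C@H]1[C@H](C(C)(C)O)CC[C@@]1(C)O
F6 | step 10 | (1R,2S,3R)-3-(2-hydroxypropan-2-yl)-1-methyl-2-{[(1-phenyl-1H-tetrazol-5-yl)sulfonyl]methyl}cyclopentan-1-ol | c1ccc(cc1)-n1nnnc1S(=O)(=O)C[C@H]1[C@H](C(C)(C)O)CC[C@@]1(C)O
F7 | step 5 | (1S,2R,5R)-5-methyl-2-(2-methyloxiran-2-yl)-6-oxabicyclo[3.2.0]heptan-7-one, both epimers at the oxirane carbon | O=C2[C@H]1[C@H](C3(C)CO3)CC[C@@]1(C)O2
A1 | alternative 1 | (4R,5S)-6-diazo-5-ethenyl-4-methyl-4-(triethylsilyloxy)cyclohex-2-en-1-one | C=C[C@H]1C(=[N+]=[N-])C(=O)C=C[C@@]1(C)O[Si](CC)(CC)CC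
A2 | alternative 1 | methyl (4R,5S)-5-ethenyl-4-methyl-4-(triethylsilyloxy)cyclopent-2-ene-1-carboxylate, C1 undefined | C=C[C@H]1C(C(=O)OC)C=C[C@@]1(C)O[Si](CC)(CC)CC
A3 | alternative 2 | methyl (3R)-2-acetyl-5-iodo-3-(prop-1-en-2-yl)pentanoate, C2 undefined | COC(=O)C(C(C)=O)[C@H](C(C)=C)CCI
A4 | alternative 2 | methyl (1S,2R,5R)-2-hydroxy-2-methyl-5-(prop-1-en-2-yl)cyclopentane-1-carboxylate | COC(=O)[C@H]1[C@H](C(C)=C)CC[C@@]1(C)O
A5 | alternative 3 | (2R,3S)-3-ethenyl-2-methyl-2-(4-methylpent-3-en-1-yl)oxirane, vinyl cis to the pentenyl chain | C=C[C@@H]1O[C@]1(C)CCC=C(C)C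
A6 | alternative 3 | (1R,2S,3R)-2-ethenyl-3-(2-hydroxypropan-2-yl)-1-methylcyclopentan-1-ol | C=C[C@H]1[C@H](C(C)(C)O)CC[C@@]1(C)O
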